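**Retrosynthetic overview**
1. Chain numbering: C1 = benzylic CH2, C2=C3(CH3), C4H2, C5=O, C6H2, cyclopentane C7–C11 (CH3 on C7 and C11), C12=O, C13H2, C14=C15(CH3)2. After a final desilylation, the target is cut at C3–C4 into an (E)-alkenyl iodide (arene half, C1–C3) and a chloromethyl ketone (cyclopentane half, C4–C15). A nickel-catalysed electroreductive cross-electrophile coupling joins the two.
2. Enabling feature: the skipped enone C2=C3–C4H2–C5=O. C4 lies α to the C5 carbonyl, so a C4–Cl bond is easily reduced to a carbonyl-stabilised radical. C3 is an sp2 carbon whose E geometry can be stored in a C–I bond. The base-free cell keeps this enone and its twin C12(=O)–C13H2–C14=C15 out of conjugation.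
3. Cyclopentane half: chloromethyl ketone ⇐ δ-lactone (temporary ring tying C5 to O–C12) ⇐ formyl ester ⇐ ozonolysis of an enol silane ⇐ enantioselective deprotonation of meso cis-1,5-dimethylbicyclo[3.3.0]octan-3-one. The cis vicinal quaternary pair C7/C11 is bought with the Weiss–Cook diketone.
4. Arene half: an arylcopper from 2-methylhydroquinone (silylation, ortho-bromination, O-methylation) plus (E)-1-bromo-3-iodobut-2-ene from but-2-yn-1-ol, where a syn borylcupration fixes the geometry.
5. Ring order: no carbocycle is built, since the arene and the cyclopentane are bought. The second five-membered ring of the bicycle is cleaved in step 5. The temporary six-membered lactone/lactol ring closes in step 7 and opens in step 9.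

Key step: step 17

Assumption 1: the lithium amide from bis(1-phenylethyl)amine has to remove a proton from the methylene group next to the future C11. The two amine enantiomers are equally available, and the one that gives this sense of induction is chosen by trial.
Assumption 2: the carbinol centre (C12) and the hemiketal centre (C5) in 10–13 are left unspecified, because both become carbonyl carbons in step 9.

**Fragment 1 (cyclopentane half)**

Step 1
Reactants: 1 cis-1,5-dimethylbicyclo[3.3.0]octane-3,7-dione
Product: 2 mono(ethylene ketal) of 1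
Conditions: ethylene glycol (1.0 equiv), p-TsOH (cat.), toluene, Dean–Stark, reflux
Reagents that add atoms: ethylene glycol, OCCO
Why: Acid-catalysed ketalisation with water removal differentiates the two equivalent carbonyl groups statistically with one equivalent of diol (unreacted 1 and bis-ketal are recycled), and no stereocentre is touched.

Step 2
Reactants: 2 mono(ethylene ketal) of 1
Product: 3 cis-1,5-dimethylbicyclo[3.3.0]octan-3-one ethylene ketal
Conditions: N2H4·H2O, KOH, diethylene glycol, 130 then 200 °C
Reagents that add atoms: none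
Why: Wolff–Kishner reduction (Huang-Minlon variant) turns the free carbonyl group into CH2 while the base-stable ketal survives.

Step 3
Reactants: 3 cis-1,5-dimethylbicyclo[3.3.0]octan-3-one ethylene ketal
Product: 4 cis-1,5-dimethylbicyclo[3.3.0]octan-3-one (meso)
Conditions: 1 M HCl, THF, rt
Reagents that add atoms: water, O
Why: Acid-catalysed ketal hydrolysis frees the ketone, and nothing else in the molecule is acid-sensitive.

Step 4
Reactants: 4 cis-1,5-dimethylbicyclo[3.3.0]octan-3-one (meso)
Product: 6 (3aS,6aR)-3a,6a-dimethyl-2-(trimethylsilyloxy)-1,3a,4,5,6,6a-hexahydropentalene, via lithium enolate 5 (not isolated)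
Conditions: C2-symmetric bis(1-phenylethyl)amine (one enantiomer, whichever gives (3aS,6aR)-6), n-BuLi, LiCl, THF, −78 °C; TMSCl, then 4 added slowly, −100 °C
Reagents that add atoms: chlorotrimethylsilane, C[Si](C)(C)Cl
Why: In this enantioselective deprotonation of a meso ketone under in situ silyl quench, the C2-symmetric chiral lithium amide distinguishes the two enantiotopic α-methylene groups, and this single choice fixes the absolute configuration at both quaternary carbons (future C7 and C11), whose cis relation is inherited from 1.

Step 5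
Reactants: 6 (3aS,6aR)-3a,6a-dimethyl-2-(trimethylsilyloxy)-1,3a,4,5,6,6a-hexahydropentalene
Product: 8 2-[(1R,2R)-2-formyl-1,2-dimethylcyclopentyl]acetic acid, via trimethylsilyl ester 7 (not isolated)
Conditions: O3, CH2Cl2, −78 °C; Me2S, −78 °C to rt; aqueous work-up
Reagents that add atoms: ozone, [O-][O+]=O
Why: Ozonolysis of a silyl enol ether with reductive work-up cleaves the C5=C12 bond into an aldehyde (C12) and a silyl ester (C5) that hydrolyses on work-up, so the two arms emerge differentiated, and neither quaternary centre carries a hydrogen that could epimerise.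

Step 6
Reactants: 8 2-[(1R,2R)-2-formyl-1,2-dimethylcyclopentyl]acetic acid
Product: 9 methyl 2-[(1R,2R)-2-formyl-1,2-dimethylcyclopentyl]acetate
Conditions: MeI, K2CO3, DMF, rt
Reagents that add atoms: iodomethane, CI
Why: SN2 O-alkylation of the carboxylate removes the acidic proton before the organometallic step, and the aldehyde cannot enolise.

Step 7
Reactants: 9 methyl 2-[(1R,2R)-2-formyl-1,2-dimethylcyclopentyl]acetate
Product: 11 (4aR,7aR)-4a,7a-dimethyl-1-(3-methylbut-2-enyl)hexahydrocyclopenta[c]pyran-3(1H)-one (both C1 epimers), via hydroxy ester 10 (not isolated)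
Conditions: BaI2, lithium biphenylide (2 equiv), THF, rt; prenyl chloride, −78 °C; 9, −78 °C; aq NH4Cl; then p-TsOH (cat.), CH2Cl2, rt
Reagents that add atoms: 1-chloro-3-methylbut-2-ene (prenyl chloride), CC(C)=CCCl
Why: Allylbarium reagents add to aldehydes at their unsubstituted α-terminus without allylic transposition, so the prenyl group should arrive linear, the aldehyde reacts ahead of the ester at −78 °C, the hydroxy ester then closes the δ-lactone (helped by the cis arrangement on the ring), and the new carbinol centre needs no control because step 9 destroys it.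

Step 8
Reactants: 11 (4aR,7aR)-4a,7a-dimethyl-1-(3-methylbut-2-enyl)hexahydrocyclopenta[c]pyran-3(1H)-one
Product: 12 (4aR,7aR)-3-(chloromethyl)-4a,7a-dimethyl-1-(3-methylbut-2-enyl)octahydrocyclopenta[c]pyran-3-ol (lactol)
Conditions: ICH2Cl, MeLi·LiBr, THF/Et2O, −78 °C; AcOH, −78 °C
Reagents that add atoms: chloroiodomethane, ClCI
Why: Chloromethyllithium, made by iodine–lithium exchange in the presence of the lactone, adds only once because the cyclic tetrahedral alkoxide does not collapse at −78 °C (carbenoid homologation of esters and lactones to chloromethyl ketones), and the hemiketal centre is of no consequence.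

Step 9
Reactants: 12 (4aR,7aR)-3-(chloromethyl)-4a,7a-dimethyl-1-(3-methylbut-2-enyl)octahydrocyclopenta[c]pyran-3-ol
Product: 14 1-[(1R,2R)-2-(3-chloro-2-oxopropyl)-1,2-dimethylcyclopentyl]-4-methylpent-3-en-1-one, via open-chain hydroxy chloroketone 13 (not isolated)
Conditions: Dess–Martin periodinane, CH2Cl2, rt
Reagents that add atoms: none
Why: Dess–Martin oxidation acts on the secondary alcohol of the open-chain tautomer and so drains the ring–chain equilibrium (the acetic acid set free speeds the opening), and the mild medium should leave the new β,γ-enone unconjugated and the C–Cl bond untouched.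

**Fragment 2 (arene half)**

Step 10
Reactants: 15 2-methylhydroquinone
Product: 16 2-methyl-4-(triisopropylsilyloxy)phenol
Conditions: TIPSCl (1.0 equiv), imidazole, CH2Cl2/DMF, 0 °C
Reagents that add atoms: chlorotriisopropylsilane, CC(C)[Si](Cl)(C(C)C)C(C)C
Why: In this silyl ether formation the bulky chlorosilane should pick the hydroxyl group that has no ortho substituent.

Step 11
Reactants: 16 2-methyl-4-(triisopropylsilyloxy)phenol
Product: 17 2-bromo-6-methyl-4-(triisopropylsilyloxy)phenol
Conditions: NBS, i-Pr2NH (cat.), CH2Cl2, 0 °C
Reagents that add atoms: N-bromosuccinimide, O=C1CCC(=O)N1Br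
Why: Electrophilic aromatic bromination is steered by the free hydroxyl group to its only open ortho position, because the para position is blocked and the positions next to the bulky silyl ether are shielded.

Step 12
Reactants: 17 2-bromo-6-methyl-4-(triisopropylsilyloxy)phenol
Product: 18 (3-bromo-4-methoxy-5-methylphenoxy)triisopropylsilane
Conditions: MeI, K2CO3, acetone, reflux
Reagents that add atoms: iodomethane, CI
Why: Williamson ether synthesis places the methyl group on the hindered oxygen, the only free one, and the triisopropylsilyl ether tolerates carbonate.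

Step 13
Reactants: 19 but-2-yn-1-ol
Product: 20 (Z)-3-(4,4,5,5-tetramethyl-1,3,2-dioxaborolan-2-yl)but-2-en-1-ol (boron trans to CH2OH)
Conditions: B2pin2, CuCl (cat.), PCy3 (cat.), NaOt-Bu (cat.), MeOH (2 equiv), toluene, rt
Reagents that add atoms: bis(pinacolato)diboron, CC1(C)OB(OC1(C)C)B1OC(C)(C)C(C)(C)O1
Why: Copper-catalysed syn borylcupration and protonation (formal hydroboration) of a propargylic alcohol places boron on the alkyne carbon remote from the oxygenated carbon, and the syn addition sets the alkene geometry (CH3 cis to CH2OH).

Step 14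
Reactants: 20 (Z)-3-(4,4,5,5-tetramethyl-1,3,2-dioxaborolan-2-yl)but-2-en-1-ol
Product: 21 (E)-3-iodobut-2-en-1-ol
Conditions: NaOH (aq), then I2, THF, 0 °C
Reagents that add atoms: iodine, II
Why: Iododeboronation of the hydroxide ate complex of an alkenylboronate proceeds with retention, so iodine takes the place of boron (only the descriptor changes from Z to E, because the priorities change).

Step 15
Reactants: 21 (E)-3-iodobut-2-en-1-ol
Product: 22 (E)-1-bromo-3-iodobut-2-ene
Conditions: CBr4, PPh3, CH2Cl2, 0 °C
Reagents that add atoms: tetrabromomethane, BrC(Br)(Br)Br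
Why: The Appel reaction converts the primary allylic alcohol into the bromide under neutral conditions without touching the alkenyl iodide or its geometry.

Step 16
Reactants: 18 (3-bromo-4-methoxy-5-methylphenoxy)triisopropylsilane; 22 (E)-1-bromo-3-iodobut-2-ene
Product: 25 {3-[(2E)-3-iodobut-2-enyl]-4-methoxy-5-methylphenoxy}triisopropylsilane, via aryllithium 23 (not isolated), via arylcopper 24 (not isolated)
Conditions: n-BuLi, THF, −78 °C; CuBr·SMe2 (1.0 equiv), −78 to −40 °C; 22, −78 to 0 °C
Reagents that add atoms: none
Why: Bromine–lithium exchange, transmetalation to copper and SN2 allylation at the primary allylic bromide attach the arene to C1, the soft arylcopper leaves the alkenyl iodide alone at low temperature, and attack at the iodine- and methyl-bearing γ-carbon is sterically disfavoured.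

**Union and end game**

Step 17
Reactants: 14 1-[(1R,2R)-2-(3-chloro-2-oxopropyl)-1,2-dimethylcyclopentyl]-4-methylpent-3-en-1-one; 25 {3-[(2E)-3-iodobut-2-enyl]-4-methoxy-5-methylphenoxy}triisopropylsilane
Product: 26 triisopropylsilyl ether of the target
Conditions: 25 (1.5 equiv), NiBr2·dme (10 mol %), 2,2'-bipyridine (10 mol %), Bu4NBF4 (0.1 M), DMF, undivided cell, Fe anode, Ni-foam cathode, constant current (about 2.5 F per mol of 14), rt; 14 added by syringe pump over the electrolysis
Reagents that add atoms: none
Why: Zerovalent nickel generated at the cathode inserts into the C3–I bond of 25 with retention of the E geometry, monovalent nickel in the same cycle abstracts chlorine from 14, and the primary radical at C4, stabilised by the C5 carbonyl, is captured by the alkenylnickel species, whereupon reductive elimination forms C3–C4 and the cathode returns nickel to its low-valent state while the dissolving iron anode balances the charge. The closest known reaction type is the nickel–bipyridine-catalysed electroreductive cross-coupling of α-chloro ketones and α-chloro esters with aryl and alkenyl halides in an undivided cell with a sacrificial anode. No ring is closed and no stereocentre is created: C7 and C11 are quaternary spectators and the alkene geometry is carried over from 25. The step needs cross- over homo-coupling, which the two different activation modes (two-electron insertion for the sp2 iodide, halogen abstraction for the carbonyl-activated sp3 chloride), the excess of 25 and the slow feed of 14 should secure. It also needs chemoselectivity and positional integrity: the catalyst works at a potential far from that of dialkyl ketones, aryl silyl ethers and isolated alkenes, and because no base and no free enolate are present, neither the new C2=C3–C4–C5=O unit nor the C12 enone should slip into conjugation. In one operation the step assembles the whole C28 skeleton from two halves of about equal size and installs the more delicate of the two skipped enones in its final oxidation state.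

Step 18
Reactants: 26 triisopropylsilyl ether of the target
Product: 27 target, 1-[(1R,2R)-2-{(4E)-6-(5-hydroxy-2-methoxy-3-methylphenyl)-4-methyl-2-oxohex-4-enyl}-1,2-dimethylcyclopentyl]-4-methylpent-3-en-1-one
Conditions: TBAF (1.1 equiv), AcOH (1.2 equiv), THF, 0 °C
Reagents that add atoms: none
Why: Fluoride-mediated cleavage of an aryl silyl ether is fast at 0 °C, and the acetic acid buffer protonates the phenoxide at once, so the two base-sensitive skipped enones should stay in place.

**Compound list**
1 | cis-1,5-dimethylbicyclo[3.3.0]octane-3,7-dione | O=C1C[C@@]2(C)CC(=O)C[C@@]2(C)C1 | starting material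
2 | mono(ethylene ketal) of 1 | O=C1C[C@@]2(C)CC3(OCCO3)C[C@@]2(C)C1 | intermediate
3 | cis-1,5-dimethylbicyclo[3.3.0]octan-3-one ethylene ketal | O1CCOC13C[C@@]2(C)CCC[C@@]2(C)C3 | intermediate
4 | cis-1,5-dimethylbicyclo[3.3.0]octan-3-one (meso) | O=C1C[C@@]2(C)CCC[C@@]2(C)C1 | intermediate
5 | lithium enolate of 4 (3aS,6aR) | [Li]OC=1C[C@@]2(C)CCC[C@@]2(C)C=1 | intermediate
6 | (3aS,6aR)-3a,6a-dimethyl-2-(trimethylsilyloxy)-1,3a,4,5,6,6a-hexahydropentalene | C[Si](C)(C)OC=1C[C@@]2(C)CCC[C@@]2(C)C=1 | intermediate
7 | trimethylsilyl 2-[(1R,2R)-2-formyl-1,2-dimethylcyclopentyl]acetate | C[Si](C)(C)OC(=O)C[C@@]1(C)CCC[C@@]1(C)C=O | intermediate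
8 | 2-[(1R,2R)-2-formyl-1,2-dimethylcyclopentyl]acetic acid | OC(=O)C[C@@]1(C)CCC[C@@]1(C)C=O | intermediate
9 | methyl 2-[(1R,2R)-2-formyl-1,2-dimethylcyclopentyl]acetate | COC(=O)C[C@@]1(C)CCC[C@@]1(C)C=O | intermediate
10 | methyl 2-[(1R,2R)-2-(1-hydroxy-4-methylpent-3-enyl)-1,2-dimethylcyclopentyl]acetate (carbinol epimers) | COC(=O)C[C@@]1(C)CCC[C@@]1(C)C(O)CC=C(C)C | intermediate
11 | (4aR,7aR)-4a,7a-dimethyl-1-(3-methylbut-2-enyl)hexahydrocyclopenta[c]pyran-3(1H)-one (C1 epimers) | O=C1C[C@@]2(C)CCC[C@@]2(C)C(CC=C(C)C)O1 | intermediate
12 | (4aR,7aR)-3-(chloromethyl)-4a,7a-dimethyl-1-(3-methylbut-2-enyl)octahydrocyclopenta[c]pyran-3-ol | OC1(CCl)C[C@@]2(C)CCC[C@@]2(C)C(CC=C(C)C)O1 | intermediate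
13 | 1-chloro-3-[(1R,2R)-2-(1-hydroxy-4-methylpent-3-enyl)-1,2-dimethylcyclopentyl]propan-2-one | ClCC(=O)C[C@@]1(C)CCC[C@@]1(C)C(O)CC=C(C)C | intermediate
14 | 1-[(1R,2R)-2-(3-chloro-2-oxopropyl)-1,2-dimethylcyclopentyl]-4-methylpent-3-en-1-one | ClCC(=O)C[C@@]1(C)CCC[C@@]1(C)C(=O)CC=C(C)C | intermediate
15 | 2-methylhydroquinone | Cc1cc(O)ccc1O | starting material
16 | 2-methyl-4-(triisopropylsilyloxy)phenol | Cc1cc(O[Si](C(C)C)(C(C)C)C(C)C)ccc1O | intermediate
17 | 2-bromo-6-methyl-4-(triisopropylsilyloxy)phenol | Cc1cc(O[Si](C(C)C)(C(C)C)C(C)C)cc(Br)c1O | intermediate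
18 | (3-bromo-4-methoxy-5-methylphenoxy)triisopropylsilane | COc1c(C)cc(O[Si](C(C)C)(C(C)C)C(C)C)cc1Br | intermediate
19 | but-2-yn-1-ol | CC#CCO | starting material
20 | (Z)-3-(4,4,5,5-tetramethyl-1,3,2-dioxaborolan-2-yl)but-2-en-1-ol | OC/C=C(\C)B1OC(C)(C)C(C)(C)O1 | intermediate
21 | (E)-3-iodobut-2-en-1-ol | OC/C=C(\C)I | intermediate
22 | (E)-1-bromo-3-iodobut-2-ene | BrC/C=C(\C)I | intermediate
23 | [2-methoxy-3-methyl-5-(triisopropylsilyloxy)phenyl]lithium | COc1c(C)cc(O[Si](C(C)C)(C(C)C)C(C)C)cc1[Li] | intermediate
24 | [2-methoxy-3-methyl-5-(triisopropylsilyloxy)phenyl]copper | COc1c(C)cc(O[Si](C(C)C)(C(C)C)C(C)C)cc1[Cu] | intermediate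
25 | {3-[(2E)-3-iodobut-2-enyl]-4-methoxy-5-methylphenoxy}triisopropylsilane | COc1c(C)cc(O[Si](C(C)C)(C(C)C)C(C)C)cc1C/C=C(\C)I | intermediate
26 | triisopropylsilyl ether of the target (1R,2R; 4E) | COc1c(C)cc(O[Si](C(C)C)(C(C)C)C(C)C)cc1C/C=C(\C)CC(=O)C[C@@]1(C)CCC[C@@]1(C)C(=O)CC=C(C)C | intermediate
27 | 1-[(1R,2R)-2-{(4E)-6-(5-hydroxy-2-methoxy-3-methylphenyl)-4-methyl-2-oxohex-4-enyl}-1,2-dimethylcyclopentyl]-4-methylpent-3-en-1-one | COc1c(C)cc(O)cc1C/C=C(\C)CC(=O)C[C@@]1(C)CCC[C@@]1(C)C(=O)CC=C(C)C | target

**Step count**
Total steps: 18. Longest linear sequence: 11 steps (steps 1–9, 17, 18).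

**Steps most likely to fail**

Step 17 (key coupling).
- What may go wrong: the C–Cl bond may be reduced to C–H before the radical is intercepted. The alkenyl iodide may dimerise. A metal enolate formed by over-reduction may add to the C12 carbonyl.
- Fallback: a polar 1,2-metallate rearrangement on boron instead of a reductive radical coupling. It sets out from 25 and 14 and comes back at 26.
- Iodide 25 is lithiated (t-BuLi, Et2O, −78 °C) to the (E)-alkenyllithium F1.
- F1 is treated with 9-methoxy-9-borabicyclo[3.3.1]nonane and then BF3·OEt2 to give the B-alkenyl-9-borabicyclo[3.3.1]nonane F2.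
- 14 and potassium 2,6-di-tert-butylphenoxide are then added (THF, 0 °C). The hindered phenoxide deprotonates the chloromethyl group and C4 binds to boron. The alkenyl group should then shift from boron to C4 with loss of chloride and retention of geometry.
- This is the known α-alkenylation of α-halo carbonyl compounds with B-alkenyl boranes. Protonolysis on work-up gives 26.

Step 4 (desymmetrisation).
- What may go wrong: the bridgehead methyl groups next to both α-methylene groups may weaken the discrimination of the enantiotopic protons, or slow the deprotonation so much that the enantiomeric purity suffers.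
- Fallback: enantioselective oxygen insertion instead of enantioselective proton removal. It sets out from 4 and comes back at 8.
- A Baeyer–Villiger monooxygenase (whole cells, air; enantiocomplementary enzyme families exist for meso bicyclic ketones) converts 4 into (4aR,7aR)-4a,7a-dimethylhexahydrocyclopenta[c]pyran-3(1H)-one F3.
- Saponification (KOH, aq THF) gives 2-[(1R,2R)-2-(hydroxymethyl)-1,2-dimethylcyclopentyl]acetic acid F4, handled as its potassium salt.
- The neopentyl primary alcohol of F4 is oxidised with TEMPO/NaOCl in the same basic medium. Acidification gives 8.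

Step 9 (oxidation through the open tautomer).
- What may go wrong: the chloromethyl hemiketal may open too reluctantly. The oxidation then stalls, and the long exposure erodes the chloroketone or moves the C14=C15 alkene into conjugation.
- Fallback: build the chloroketone from a keto acid, so that no hemiketal can form. It sets out from 11 and comes back at 14.
- Lactone 11 is opened with KOH and alkylated in the same flask with allyl bromide to the hydroxy allyl ester F5.
- F5 is oxidised at once (Dess–Martin periodinane) to the keto allyl ester F6.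
- Pd(PPh3)4 and morpholine remove the allyl group under neutral conditions to give the keto acid F7.
- Isobutyl chloroformate and N-methylmorpholine give the mixed anhydride F8, and diazomethane converts F8 into the diazoketone F9.
- HCl in Et2O at −20 °C (Nierenstein-type hydrochlorination) gives 14.

**Further compounds**
F1 | step 17 | (E)-alkenyllithium from 25 | COc1c(C)cc(O[Si](C(C)C)(C(C)C)C(C)C)cc1C/C=C(\C)[Li]
F2 | step 17 | B-[(E)-alkenyl]-9-borabicyclo[3.3.1]nonane from 25 | COc1c(C)cc(O[Si](C(C)C)(C(C)C)C(C)C)cc1C/C=C(\C)B1C2CCCC1CCC2
F3 | step 4 | (4aR,7aR)-4a,7a-dimethylhexahydrocyclopenta[c]pyran-3(1H)-one | O=C1C[C@@]2(C)CCC[C@@]2(C)CO1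
F4 | step 4 | 2-[(1R,2R)-2-(hydroxymethyl)-1,2-dimethylcyclopentyl]acetic acid | OC(=O)C[C@@]1(C)CCC[C@@]1(C)CO
F5 | step 9 | allyl 2-[(1R,2R)-2-(1-hydroxy-4-methylpent-3-enyl)-1,2-dimethylcyclopentyl]acetate | C=CCOC(=O)C[C@@]1(C)CCC[C@@]1(C)C(O)CC=C(C)C
F6 | step 9 | allyl 2-[(1R,2R)-1,2-dimethyl-2-(4-methylpent-3-enoyl)cyclopentyl]acetate | C=CCOC(=O)C[C@@]1(C)CCC[C@@]1(C)C(=O)CC=C(C)C
F7 | step 9 | 2-[(1R,2R)-1,2-dimethyl-2-(4-methylpent-3-enoyl)cyclopentyl]acetic acid | OC(=O)C[C@@]1(C)CCC[C@@]1(C)C(=O)CC=C(C)C
F8 | step 9 | isobutyl carbonic mixed anhydride of F7 | CC(C)COC(=O)OC(=O)C[C@@]1(C)CCC[C@@]1(C)C(=O)CC=C(C)C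
F9 | step 9 | 1-[(1R,2R)-2-(3-diazo-2-oxopropyl)-1,2-dimethylcyclopentyl]-4-methylpent-3-en-1-one | [N-]=[N+]=CC(=O)C[C@@]1(C)CCC[C@@]1(C)C(=O)CC=C(C)C
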